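The ratio of other capture product to target was wanted at three times in a new flask, and I kept a ledger from the two earlier runs to reach it.

| flask | starting material | first nucleophile | second nucleophile | remark | time |
|---|---|---|---|---|---|
| oak | 0.56 M | 0.95 equiv | 1.2 equiv | run made earlier |  |
| larch | 1.3 M | 0.95 equiv | 1.2 equiv | run made earlier |  |
| flask | 0.84 M | 0.950 equiv | 1.20 equiv |  | 4.0 min |

| run | time / min | other capture product / % | target / % | starting material / % |
|---|---|---|---|---|
| oak | 0.250 | 19 | 65 | 15 |
| oak | 0.833 | 18 | 81 | 1 |
| oak | 1.33 | 16 | 81 | 0 |
| oak | 2.00 | 17 | 81 | 0 |
| oak | 3.00 | 14 | 82 | 1 |
| oak | 4.00 | 20 | 85 | 3 |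
| larch | 0.333 | 19 | 68 | 12 |
| larch | 0.500 | 21 | 77 | 4 |
| larch | 0.833 | 22 | 82 | 1 |
| larch | 1.33 | 21 | 83 | 5 |
| larch | 2.50 | 20 | 83 | 2 |
| larch | 4.00 | 17 | 85 | 0 |

(each reading ± 2 percentage points)
- ratio of other capture product to target at 0.20 s
- ratio of other capture product to target at 6.0 s
- ratio of other capture product to target at 4.0 min
- the numbers in the tables scatter by 2 percentage points (one standard deviation)

I booked the starting material first. Late readings (from 0.833 min on) averaged 18.3% other capture product and 82.6% target, together 101%, so the books closed within the scatter, at a late ratio of 0.222.

Then I booked the second nucleophile. Its charge was 1.2 equiv, so I took the capture share, the fraction of the charged second nucleophile that ended as other capture product, as 15.3%. The other 84.7% stood in no peak I was shown.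

The oak run showed when that share was earned. At 0.250 min its other capture product already read 19%, level with the plateau, while 15% of starting material remained, and the ratio read 0.292. That reading gives starting material a half-life of 5.48 s, and the larch run gives 6.53 s. Working with the fraction left, I expected 46.8% of starting material at 6.0 s. If the other capture product were complete by then, the ratio would be 0.526. I committed to that figure, to a larger ratio still at 0.20 s, and to 0.222 at 4.0 min.

The forecast gave 0.29, 0.27 and 0.22, and for the late drift it offered “A slow leak of other product, or a slightly more selective later capture”. It parted from my reckoning at the early times.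

The flask gave 2.86, 0.458 and 0.229.

    starting material → intermediate (k = 0.121 /s)
    first nucleophile + intermediate → target (k = 5.65 /M/s)
    second nucleophile + intermediate → other capture product (k = 17.7 /M/s)
    second nucleophile → decomposed reagent (k = 1.02 /s)
    second nucleophile ⇌ dormant form (K = 2.20, k = 1.82 /s)

By decomposition alone, the second nucleophile had a half-life of 0.68 s, against 5.73 s for starting material by its own step. At 0.0207 min in the flask, it was going to decomposed reagent 4.4 times as fast as to other capture product. At 4.00 min the flask held 84.5% of its charge of second nucleophile as decomposed reagent and a capture share of 15.5%, against the 15.3% I had reckoned from the readings. In the neighbour flask charged with 0.480 equiv of second nucleophile, my share reckoned 7.34% of other capture product, and that flask held 9.34%.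

(The numbers in the tables are calculated for an exercise, and the scatter is random.)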